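**Retrosynthetic overview**

1. Labels: bicyclo[3.2.1]octane core C1(Me)–C2(enol C–OH)–C3(acyl)–C4(=O)–C5–C6(H)–C7(H2), with C8(=O) as the one-carbon bridge between C1 and C5; fused cyclopentane C5–C6–C9(Me2)–C10–C11; C12 is the carbinol carbon on C10.
2. Feature used: C5, C8(=O), C7 and C6 form, without C1, a cyclobutanone fused to the cyclopentane at C5–C6. That is the [2+2] adduct of a ketene C5=C8=O (C5 also carrying the future C4 as an ester) and a vinyl group C6=C7 joined through C11–C10–C9.
3. Late disconnections: C3 acyl group (O-acylation, O→C shift); C3–C4 (Dieckmann closure of a C1 acetyl group onto the C5 ester); C1–C2 and C1–Me (aldol and methylation of the cyclopentanone enolate); C1 itself (CH2N2 expansion of the cyclobutanone between C8 and C7).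
4. Key disconnection: C5–C6 and C7–C8 by intramolecular ketene–alkene [2+2] of ethoxycarbonylketene 17, generated by Wolff rearrangement of diazo keto ester 16. Compound 16 comes from aldehyde 14 (Roskamp, diazo transfer); 14 comes from an Evans prenylation of the 3,3-dimethylpent-4-enoyl imide (sets C10), MeLi addition (C12) and chemoselective ozonolysis.
5. Ring order: cyclopentane and cyclobutanone together (step 10), cyclobutanone to cyclopentanone (step 11), six-membered dione ring last (step 15).

Key step: step 10

Remark: the angular ester is carried as the ethyl ester, because ethyl diazoacetate is the commercial Roskamp partner and the alkoxy group leaves as ethanol in step 15; keto–enol tautomers are drawn in one form.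

**Route**

Step 1
Reactants: 1 3,3-dimethylpent-4-enoic acid; 2 (S)-4-benzyl-1,3-oxazolidin-2-one
Product: 4 (S)-4-benzyl-3-(3,3-dimethylpent-4-enoyl)-1,3-oxazolidin-2-one, via mixed pivalic anhydride 3 (not isolated)
Conditions: PivCl, Et3N, THF, −20 °C; then LiCl, 2, rt
Reagents that add atoms: none
Why: N-acylation of the oxazolidinone through the mixed pivalic anhydride (LiCl/Et3N protocol) is the standard entry to Evans imides and creates no stereocentre.

Step 2
Reactants: 4 (S)-4-benzyl-3-(3,3-dimethylpent-4-enoyl)-1,3-oxazolidin-2-one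
Product: 6 (S)-4-benzyl-3-[(2S)-5-methyl-2-(2-methylbut-3-en-2-yl)hex-4-enoyl]-1,3-oxazolidin-2-one, via sodium Z-enolate 5 (not isolated)
Conditions: NaN(SiMe3)2, THF, −78 °C; prenyl bromide, −78 → −30 °C
Reagents that add atoms: prenyl bromide (1-bromo-3-methylbut-2-ene), CC(C)=CCBr
Why: Evans asymmetric alkylation, in which the chelated Z-enolate 5 is attacked by the reactive allylic bromide on the face opposite the benzyl group, which should set C10 as S (the CMe2CH=CH2 group outranks the incoming CH2).

Step 3
Reactants: 6 (S)-4-benzyl-3-[(2S)-5-methyl-2-(2-methylbut-3-en-2-yl)hex-4-enoyl]-1,3-oxazolidin-2-one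
Product: 8 (2S)-5-methyl-2-(2-methylbut-3-en-2-yl)hex-4-enoic acid, via lithium percarboxylate 7 (not isolated)
Conditions: LiOH, H2O2, THF/H2O, 0 °C; aq. Na2SO3; then HCl to pH 2
Reagents that add atoms: hydrogen peroxide (as LiOOH), OO
Why: Hydroperoxide-mediated imide hydrolysis cleaves even hindered N-acyl oxazolidinones at the exocyclic carbonyl without epimerising C10, and the percarboxylate is reduced by sulfite before acidification so that the prenyl alkene is not epoxidised.

Step 4
Reactants: 8 (2S)-5-methyl-2-(2-methylbut-3-en-2-yl)hex-4-enoic acid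
Product: 9 methyl (2S)-5-methyl-2-(2-methylbut-3-en-2-yl)hex-4-enoate
Conditions: TMSCHN2, PhMe/MeOH, 0 °C → rt
Reagents that add atoms: (trimethylsilyl)diazomethane, C[Si](C)(C)C=[N+]=[N-]
Why: Diazoalkane esterification is neutral, tolerates the hindered carboxyl group and leaves C10 and both alkenes untouched.

Step 5
Reactants: 9 methyl (2S)-5-methyl-2-(2-methylbut-3-en-2-yl)hex-4-enoate
Product: 11 (3S)-2,6-dimethyl-3-(2-methylbut-3-en-2-yl)hept-5-en-2-ol, via methyl ketone 10 (not isolated)
Conditions: MeLi (4 equiv), Et2O, −78 → 0 °C; H2O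
Reagents that add atoms: methyllithium, [Li]C
Why: Double organolithium addition to the ester through ketone 10 builds the carbinol carbon C12, and carbonyl addition should outrun removal of the shielded C10–H, so the stereocentre is kept.

Step 6
Reactants: 11 (3S)-2,6-dimethyl-3-(2-methylbut-3-en-2-yl)hept-5-en-2-ol
Product: 12 triethyl{[(3S)-2,6-dimethyl-3-(2-methylbut-3-en-2-yl)hept-5-en-2-yl]oxy}silane
Conditions: TESOTf, 2,6-lutidine, CH2Cl2, 0 °C → rt
Reagents that add atoms: triethylsilyl triflate, CC[Si](CC)(CC)OS(=O)(=O)C(F)(F)F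
Why: Silyl triflate with 2,6-lutidine silylates hindered tertiary alcohols, and the TES ether masks the hydroxyl that would otherwise capture the ketene of step 10 as a lactone.

Step 7
Reactants: 12 triethyl{[(3S)-2,6-dimethyl-3-(2-methylbut-3-en-2-yl)hept-5-en-2-yl]oxy}silane
Product: 14 (3S)-4,4-dimethyl-3-[2-(triethylsilyloxy)propan-2-yl]hex-5-enal, via secondary ozonide 13 (not isolated)
Conditions: O3 (1 equiv, Sudan Red 7B end-point), CH2Cl2, −78 °C; PPh3, −78 °C → rt
Reagents that add atoms: ozone, [O-][O+]=O
Why: Chemoselective ozonolysis, in which the electron-rich trisubstituted prenyl alkene should react far faster than the monosubstituted vinyl group on quaternary C9, and reduction of ozonide 13 releases the aldehyde with C10 now β to the carbonyl and not epimerisable.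

Step 8
Reactants: 14 (3S)-4,4-dimethyl-3-[2-(triethylsilyloxy)propan-2-yl]hex-5-enal
Product: 15 ethyl (5S)-6,6-dimethyl-3-oxo-5-[2-(triethylsilyloxy)propan-2-yl]oct-7-enoate
Conditions: N2CHCO2Et, SnCl2 (10 mol%), CH2Cl2, rt
Reagents that add atoms: ethyl diazoacetate, CCOC(=O)C=[N+]=[N-]
Why: Roskamp reaction, in which Lewis-acid-catalysed addition of the diazo ester to the unhindered aldehyde is followed by 1,2-hydride shift and loss of N2 to give the β-keto ester in one operation.

Step 9
Reactants: 15 ethyl (5S)-6,6-dimethyl-3-oxo-5-[2-(triethylsilyloxy)propan-2-yl]oct-7-enoate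
Product: 16 ethyl (5S)-2-diazo-6,6-dimethyl-3-oxo-5-[2-(triethylsilyloxy)propan-2-yl]oct-7-enoate
Conditions: p-ABSA, Et3N, MeCN, 0 °C → rt
Reagents that add atoms: 4-acetamidobenzenesulfonyl azide, CC(=O)Nc1ccc(cc1)S(=O)(=O)N=[N+]=[N-]
Why: Regitz diazo transfer to the doubly activated methylene of a β-keto ester is general and leaves the silyl ether and the alkene untouched.

Step 10
Reactants: 16 ethyl (5S)-2-diazo-6,6-dimethyl-3-oxo-5-[2-(triethylsilyloxy)propan-2-yl]oct-7-enoate
Product: 18 ethyl (1S,3S,5S)-4,4-dimethyl-7-oxo-3-[2-(triethylsilyloxy)propan-2-yl]bicyclo[3.2.0]heptane-1-carboxylate, via ethoxycarbonylketene 17 (not isolated)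
Conditions: PhMe (0.005 M), 150 °C, sealed vessel (microwave)
Reagents that add atoms: none
Why: Heating expels N2 from 16 and C11 migrates from C8 to C5 (Wolff rearrangement) to give ketene 17, whose electrophilic carbonyl carbon C8 bonds to the terminal vinyl carbon C7 while the ketene α-carbon C5 bonds to the internal carbon C6 in a thermal [π2s+π2a] ketene–alkene cycloaddition. The closest known reaction type is the intramolecular [2+2] cycloaddition of hept-6-enoyl-type ketenes (three-atom tether, monosubstituted alkene) to bicyclo[3.2.0]heptan-6-ones, here with an alkoxycarbonylketene generated by Wolff rearrangement of a 2-diazo-3-oxo ester. The cyclopentane closes by C5–C6 bond formation as a five-membered, exo-type closure over the tether C11–C10–C9, and the cyclobutanone closes by the C8–C7 bond of the same cycloaddition, which can only give the cis ring fusion. C5 and C6 are therefore fixed relative to each other by the tether, and their absolute sense is set by C10: in the envelope-like transition state the bulky CMe2OSiEt3 group sits pseudo-equatorial, which places C7 cis to C12. The step needs periselectivity for [2+2] over oxa-[4+2] addition of the acylketene unit, ene reaction and dimerisation; the tether cannot span the ester oxygen and C8 without a bridgehead alkene, C9 carries no allylic hydrogen, and high dilution together with the gem-dimethyl group at C9 favours the intramolecular path. The polarity-matched regiochemistry (C8 to the less substituted alkene carbon) is the normal one for a monosubstituted alkene, so the fused and not the bridged cyclobutanone is expected.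

Step 11
Reactants: 18 ethyl (1S,3S,5S)-4,4-dimethyl-7-oxo-3-[2-(triethylsilyloxy)propan-2-yl]bicyclo[3.2.0]heptane-1-carboxylate
Product: 19 ethyl (3aS,5S,6aS)-4,4-dimethyl-1-oxo-5-[2-(triethylsilyloxy)propan-2-yl]hexahydropentalene-6a(1H)-carboxylate
Conditions: CH2N2 (excess), Et2O, 0 °C → rt
Reagents that add atoms: diazomethane, C=[N+]=[N-]
Why: Diazomethane ring expansion of the strained cyclobutanone, in which the CH2 carbon C7 should migrate in preference to the quaternary, ester-bearing C5 (an electron-poor carbon is a poor migrating group), so C1 is inserted between C8 and C7, and the much less reactive cyclopentanone is not homologated further.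

Step 12
Reactants: 19 ethyl (3aS,5S,6aS)-4,4-dimethyl-1-oxo-5-[2-(triethylsilyloxy)propan-2-yl]hexahydropentalene-6a(1H)-carboxylate
Product: 21 2-methyl derivative of 19 (methyl on C1; mixture of C1 epimers), via lithium enolate 20 (not isolated)
Conditions: LiN(SiMe3)2, THF, −78 °C; MeI, −78 → −20 °C
Reagents that add atoms: iodomethane, CI
Why: Enolate alkylation at the only enolisable position (C5 is quaternary) installs the C1 methyl group, and the configuration formed at C1 does not matter because the centre is planarised again in step 13.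

Step 13
Reactants: 21 2-methyl derivative of 19 (mixture of C1 epimers)
Product: 23 aldol adduct carrying methyl and 1-hydroxyethyl on C1 (hydroxyethyl cis to the angular ester; carbinol epimers), via lithium enolate 22 (not isolated)
Conditions: LiN(iPr)2, THF, −78 → −20 °C; CH3CHO, −78 °C; AcOH, −78 °C
Reagents that add atoms: acetaldehyde, CC=O
Why: Aldol addition of the tetrasubstituted lithium enolate creates quaternary C1, with the aldehyde expected on the convex face of the cis-bicyclo[3.3.0]octane (the face of the angular ester and H6, the concave face being screened by the folded second ring and its C9 methyl group), so that the new C1–C2 bond ends cis to the ester, and the cold acidic quench forestalls retro-aldol reversal.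

Step 14
Reactants: 23 aldol adduct (carbinol epimers)
Product: 24 1,3-diketone carrying methyl and acetyl on C1 (acetyl cis to the angular ester)
Conditions: Dess–Martin periodinane, CH2Cl2, 0 °C → rt
Reagents that add atoms: none
Why: Dess–Martin oxidation converts both carbinol epimers into the same non-enolisable 1,3-diketone under near-neutral conditions that avoid retro-aldol cleavage.

Step 15
Reactants: 24 1,3-diketone carrying methyl and acetyl on C1
Product: 27 TES-protected bicyclo[3.2.1]octane-2,4,8-trione fused to the cyclopentane (largely enolised), via acetyl lithium enolate 25 (not isolated), via trione lithium enolate 26 (not isolated)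
Conditions: LiN(SiMe3)2 (2.2 equiv), THF, −78 → 0 °C; cold 1 M HCl work-up
Reagents that add atoms: none
Why: Dieckmann condensation in which the acetyl methyl group C3 is the only acidic site, its enolate 25 attacks the cis-disposed angular ester in a six-membered closure (C3–C4), and immediate deprotonation of the product to the stabilised enolate 26 drives the reaction and shields the ring from retro-Claisen cleavage.

Step 16
Reactants: 27 TES-protected trione; 28 (R)-2-methylbutanoic acid
Product: 30 TES ether of the target (C3-acyl triketone), via enol ester 29 (not isolated)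
Conditions: DCC, DMAP (1.2 equiv), CH2Cl2, 0 °C → rt
Reagents that add atoms: none
Why: Steglich O-acylation of the cyclic 1,3-dione followed by DMAP-mediated O→C acyl migration (the standard route to 2-acyl cycloalkane-1,3-diones) places the acyl group on C3, and the side-chain stereocentre is carried in from 28 under conditions with no base stronger than DMAP.

Step 17
Reactants: 30 TES ether of the target
Product: 31 target CNP0207052.1
Conditions: HF·pyridine, THF/pyridine, 0 °C → rt
Reagents that add atoms: none
Why: Fluoride-mediated desilylation with buffered HF·pyridine frees the tertiary carbinol without affecting the acidic enolised triketone or any stereocentre.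

**Compound list**

1 | 3,3-dimethylpent-4-enoic acid | C=CC(C)(C)CC(=O)O | starting material
2 | (S)-4-benzyl-1,3-oxazolidin-2-one | O=C1N[C@@H](Cc2ccccc2)CO1 | starting material
3 | 3,3-dimethylpent-4-enoic pivalic anhydride | C=CC(C)(C)CC(=O)OC(=O)C(C)(C)C | intermediate
4 | (S)-4-benzyl-3-(3,3-dimethylpent-4-enoyl)-1,3-oxazolidin-2-one | O=C1OC[C@H](Cc2ccccc2)N1C(=O)CC(C)(C)C=C | intermediate
5 | sodium Z-enolate of 4 | [Na+].[O-]/C(=C\C(C)(C)C=C)N1C(=O)OC[C@@H]1Cc1ccccc1 | intermediate
6 | (S)-4-benzyl-3-[(2S)-5-methyl-2-(2-methylbut-3-en-2-yl)hex-4-enoyl]-1,3-oxazolidin-2-one | O=C1OC[C@H](Cc2ccccc2)N1C(=O)[C@@H](CC=C(C)C)C(C)(C)C=C | intermediate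
7 | lithium (2S)-5-methyl-2-(2-methylbut-3-en-2-yl)hex-4-eneperoxoate | [Li+].[O-]OC(=O)[C@@H](CC=C(C)C)C(C)(C)C=C | intermediate
8 | (2S)-5-methyl-2-(2-methylbut-3-en-2-yl)hex-4-enoic acid | OC(=O)[C@@H](CC=C(C)C)C(C)(C)C=C | intermediate
9 | methyl (2S)-5-methyl-2-(2-methylbut-3-en-2-yl)hex-4-enoate | COC(=O)[C@@H](CC=C(C)C)C(C)(C)C=C | intermediate
10 | (3S)-6-methyl-3-(2-methylbut-3-en-2-yl)hept-5-en-2-one | CC(=O)[C@@H](CC=C(C)C)C(C)(C)C=C | intermediate
11 | (3S)-2,6-dimethyl-3-(2-methylbut-3-en-2-yl)hept-5-en-2-ol | CC(C)(O)[C@@H](CC=C(C)C)C(C)(C)C=C | intermediate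
12 | triethyl{[(3S)-2,6-dimethyl-3-(2-methylbut-3-en-2-yl)hept-5-en-2-yl]oxy}silane | CC[Si](CC)(CC)OC(C)(C)[C@@H](CC=C(C)C)C(C)(C)C=C | intermediate
13 | 3,3-dimethyl-5-{(2S)-3,3-dimethyl-2-[2-(triethylsilyloxy)propan-2-yl]pent-4-en-1-yl}-1,2,4-trioxolane (ozonide; epimers at the ring CH) | CC1(C)OOC(C[C@H](C(C)(C)O[Si](CC)(CC)CC)C(C)(C)C=C)O1 | intermediate
14 | (3S)-4,4-dimethyl-3-[2-(triethylsilyloxy)propan-2-yl]hex-5-enal | O=CC[C@H](C(C)(C)O[Si](CC)(CC)CC)C(C)(C)C=C | intermediate
15 | ethyl (5S)-6,6-dimethyl-3-oxo-5-[2-(triethylsilyloxy)propan-2-yl]oct-7-enoate | CCOC(=O)CC(=O)C[C@H](C(C)(C)O[Si](CC)(CC)CC)C(C)(C)C=C | intermediate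
16 | ethyl (5S)-2-diazo-6,6-dimethyl-3-oxo-5-[2-(triethylsilyloxy)propan-2-yl]oct-7-enoate | CCOC(=O)C(=[N+]=[N-])C(=O)C[C@H](C(C)(C)O[Si](CC)(CC)CC)C(C)(C)C=C | intermediate
17 | ethyl (4S)-5,5-dimethyl-2-(oxomethylidene)-4-[2-(triethylsilyloxy)propan-2-yl]hept-6-enoate (tethered ethoxycarbonylketene) | CCOC(=O)C(=C=O)C[C@H](C(C)(C)O[Si](CC)(CC)CC)C(C)(C)C=C | intermediate
18 | ethyl (1S,3S,5S)-4,4-dimethyl-7-oxo-3-[2-(triethylsilyloxy)propan-2-yl]bicyclo[3.2.0]heptane-1-carboxylate (cis-fused; side chain cis to the cyclobutanone) | CCOC(=O)[C@@]12C[C@H](C(C)(C)O[Si](CC)(CC)CC)C(C)(C)[C@@H]1CC2=O | intermediate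
19 | ethyl (3aS,5S,6aS)-4,4-dimethyl-1-oxo-5-[2-(triethylsilyloxy)propan-2-yl]hexahydropentalene-6a(1H)-carboxylate | CCOC(=O)[C@@]12C[C@H](C(C)(C)O[Si](CC)(CC)CC)C(C)(C)[C@@H]1CCC2=O | intermediate
20 | lithium enolate of 19 (C8–O, C8=C1) | CCOC(=O)[C@@]12C[C@H](C(C)(C)O[Si](CC)(CC)CC)C(C)(C)[C@@H]1CC=C2[O-].[Li+] | intermediate
21 | 2-methyl derivative of 19 (methyl on C1; C1 epimers) | CCOC(=O)[C@@]12C[C@H](C(C)(C)O[Si](CC)(CC)CC)C(C)(C)[C@@H]1CC(C)C2=O | intermediate
22 | lithium enolate of 21 (tetrasubstituted) | CCOC(=O)[C@@]12C[C@H](C(C)(C)O[Si](CC)(CC)CC)C(C)(C)[C@@H]1CC(C)=C2[O-].[Li+] | intermediate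
23 | aldol adduct: C1 carries methyl and 1-hydroxyethyl, hydroxyethyl cis to the angular ester (carbinol epimers) | CCOC(=O)[C@@]12C[C@H](C(C)(C)O[Si](CC)(CC)CC)C(C)(C)[C@@H]1C[C@@](C)(C(C)O)C2=O | intermediate
24 | 1,3-diketone: C1 carries methyl and acetyl, acetyl cis to the angular ester | CCOC(=O)[C@@]12C[C@H](C(C)(C)O[Si](CC)(CC)CC)C(C)(C)[C@@H]1C[C@@](C)(C(C)=O)C2=O | intermediate
25 | lithium enolate of the acetyl group of 24 | CCOC(=O)[C@@]12C[C@H](C(C)(C)O[Si](CC)(CC)CC)C(C)(C)[C@@H]1C[C@@](C)(C(=C)[O-])C2=O.[Li+] | intermediate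
26 | lithium enolate of trione 27 | [Li+].[O-]C1=CC(=O)[C@]2(C)C[C@H]3C(C)(C)[C@@H](C(C)(C)O[Si](CC)(CC)CC)C[C@]13C2=O | intermediate
27 | TES-protected trione: cyclopentane-fused 1-methylbicyclo[3.2.1]octane-2,4,8-trione (drawn as the diketo form) | O=C1CC(=O)[C@]2(C)C[C@H]3C(C)(C)[C@@H](C(C)(C)O[Si](CC)(CC)CC)C[C@]13C2=O | intermediate
28 | (R)-2-methylbutanoic acid | CC[C@@H](C)C(=O)O | starting material
29 | enol (R)-2-methylbutanoate of 27 (one of the two enol-ester regioisomers drawn; both converge) | CC[C@@H](C)C(=O)OC1=CC(=O)[C@]2(C)C[C@H]3C(C)(C)[C@@H](C(C)(C)O[Si](CC)(CC)CC)C[C@]13C2=O | intermediate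
30 | TES ether of the target | CC[C@@H](C)C(=O)C1=C(O)[C@]2(C)C[C@H]3C(C)(C)[C@@H](C(C)(C)O[Si](CC)(CC)CC)C[C@@]3(C1=O)C2=O | intermediate
31 | CNP0207052.1 | CC[C@@H](C)C(=O)C1=C(O)[C@]2(C)C[C@H]3C(C)(C)[C@@H](C(C)(C)O)C[C@@]3(C1=O)C2=O | target

**Step count and risks**

Total steps: 17. Longest linear sequence: 17 steps (1 to 31); 2 and 28 enter as purchased materials.

Steps most likely to fail:

Step 10. At the temperature needed for nitrogen loss the ketene may be lost to dimerisation or to capture by unchanged diazo compound, the diazo group may add to the vinyl group through a carbene, and facial selectivity may be eroded. The fallback separates ketene formation from cycloaddition and sets out from 16. Irradiation (350 nm) in THF/H2O at rt should effect the Wolff rearrangement with capture of the ketene by water to give the malonic half-ester (4S)-2-(ethoxycarbonyl)-5,5-dimethyl-4-[2-(triethylsilyloxy)propan-2-yl]hept-6-enoic acid F1. Treatment with 1-chloro-N,N,2-trimethylprop-1-en-1-amine in CH2Cl2 should convert it under neutral conditions into the acid chloride ethyl (4S)-2-(chlorocarbonyl)-5,5-dimethyl-4-[2-(triethylsilyloxy)propan-2-yl]hept-6-enoate F2. Slow addition of this to Et3N in PhMe at 80 °C should regenerate ketene 17 by dehydrochlorination, at lower temperature and with no diazo compound present, and the route is rejoined at 18.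

Step 13. The congested lithium aldolate may revert by retro-aldol reaction, may lactonise onto the neighbouring ester, and the enolate may discriminate its two faces incompletely. The fallback sets out from 21. TMSOTf and Et3N in CH2Cl2 should give the trimethylsilyl enol ether of 21 F3 (only one regioisomer is possible). A Mukaiyama aldol addition to acetaldehyde with BF3·OEt2 at −78 °C, which does not pass through a free basic aldolate, should then deliver 23, where the route is rejoined.

Step 15. The ethoxide set free may attack the non-enolisable 1,3-diketone (retro-Claisen loss of the acetyl group) or the bridging ketone before ring closure is complete. The fallback closes the same C3–C4 bond at the aldehyde oxidation level, so that no alkoxide is expelled, and sets out from 24. LiAlH4 in THF should reduce the ester and both ketones to the triol F4. Excess Dess–Martin periodinane should give the diketo aldehyde F5. Piperidine/AcOH in CH2Cl2 should then promote an intramolecular aldol addition of the acetyl group to the aldehyde to give the hydroxy dione F6. A final Dess–Martin oxidation returns to the route at 27.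

Further compounds
F1 | step 10 | (4S)-2-(ethoxycarbonyl)-5,5-dimethyl-4-[2-(triethylsilyloxy)propan-2-yl]hept-6-enoic acid (C2 epimers) | CCOC(=O)C(C[C@H](C(C)(C)O[Si](CC)(CC)CC)C(C)(C)C=C)C(=O)O
F2 | step 10 | ethyl (4S)-2-(chlorocarbonyl)-5,5-dimethyl-4-[2-(triethylsilyloxy)propan-2-yl]hept-6-enoate (C2 epimers) | CCOC(=O)C(C[C@H](C(C)(C)O[Si](CC)(CC)CC)C(C)(C)C=C)C(Cl)=O
F3 | step 13 | trimethylsilyl enol ether of 21 | CCOC(=O)[C@@]12C[C@H](C(C)(C)O[Si](CC)(CC)CC)C(C)(C)[C@@H]1CC(C)=C2O[Si](C)(C)C
F4 | step 15 | triol from reduction of 24 (C4 hydroxymethyl, C8 and C2 carbinols; carbinol epimers) | OC[C@@]12C[C@H](C(C)(C)O[Si](CC)(CC)CC)C(C)(C)[C@@H]1C[C@@](C)(C(C)O)C2O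
F5 | step 15 | diketo aldehyde (C4 formyl, C8 ketone, C1 acetyl) | O=C[C@@]12C[C@H](C(C)(C)O[Si](CC)(CC)CC)C(C)(C)[C@@H]1C[C@@](C)(C(C)=O)C2=O
F6 | step 15 | 4-hydroxy analogue of 27 (bicyclo[3.2.1]octane-2,8-dione with C4 carbinol; epimers) | OC1CC(=O)[C@]2(C)C[C@H]3C(C)(C)[C@@H](C(C)(C)O[Si](CC)(CC)CC)C[C@]13C2=O
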